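Its constants are made up; no experiment stands behind them.

The charges set 0.0900 M of J against the 0.0950 M of X that Z leaves uncapped, so J is the limiting reagent.

| flask | X | J | Z | G | time |
|---|---|---|---|---|---|
| green | 0.10 M | 0.0900 M | 5.00 mM | 0.0200 M | 8.0 h |
| blue | 0.10 M | 0.0900 M | 5.00 mM | 0.00600 M | 8.0 h |

    X + J → X.J (k1 = 3.6 M⁻¹ min⁻¹)
    X + Z → X.Z (k2 = 63 M⁻¹ min⁻¹)
    J + G → J.G (k3 = 4.9 M⁻¹ min⁻¹)
    J → L (k4 = 0.031 min⁻¹)

- which of the two ends with the longer chains by the average number of monomer units in a chain (unreacted monomers counted as chains of one) ("neither" if they lie within 10%) (green / blue / neither)
- average number of monomer units in a chain (unreacted monomers counted as chains of one) at the end, green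
- average number of monomer units in a chain (unreacted monomers counted as chains of one) at the end, blue

- each monomer carries two end groups and Z one, which caps an end: a chain counts once for every two ends that are left, dead ends included; the units are half of the end groups of the two monomers charged
- run time (green): 8.0 h

I wrote the balance of J. Each step that uses J is first order in J, so dividing one rate by another removes both J and time. I let Z cap first, and I let J be spent within the run, since its half-life by J → L alone is 0.37 h. The toll is the constant of J → L over that of X + J → X.J, 0.00861 M: the L laid down for each natural-log fall of X. G left follows X with the power p, 1.36. For X left at x: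

J spent = (free X − x) + (G charged − G charged × (x/free X)^p) + toll × ln(free X/x)

Each link removes a chain, so length = units/(units − links), with 0.0950 M of units. With nothing lost, the ceiling is 19.0. Then I tried values of x. A bill under the J charged means X falls further, and a bill over it means X stops sooner.

green, x = 0.0333 M: bill 0.0859 M, so length above 2.85

green, x = 0.0286 M: bill 0.0929 M, so length below 3.32

blue, x = 0.0233 M: bill 0.0889 M, so length above 4.08

blue, x = 0.0222 M: bill 0.0905 M, so length below 4.28

The forecast gave 3.1 for green (2.95 to 3.3) and 4.2 for blue (3.95 to 4.5), with blue longer: “Blue has less G to waste J”. Both central values lay inside my brackets.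

The simulation gave 3.12 for green and 4.22 for blue, so blue ended longer.

The difference in G is the main reason: with that difference taken away, so that blue held the G of green, the length was 3.12, not 4.22. With 23% of its X left, blue's toll comes to 0.0124 M of L, and its L of 0.0124 M exceeded green's 0.00976 M, yet J.G took 0.00515 M against 0.0157 M. With 0.25 M of X in blue's recipe, there are 0.170 M of units and 0.245 M of free X. The toll is at most 0.00394 M, which with 0.00600 M of G puts the length between 1.89 and 2.12. The computed length was 1.97.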